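**Plan**

1. Retrosynthesis: the pyran bonds O–C4 and C5–C1′ are cut together (hetero-Diels–Alder) to (−)-β-caryophyllene and isobutylidenesyncarpic acid. The C4 methyl and the E-C4=C5 alkene go back to the C4 ketone of a (Z)-cyclononenone. The nine-membered ring is then folded across C4–C8 to a cyclobuta-fused hydrindenol tosylate, which is taken apart at C4–C5, C7–C8, C4–C8 and the cyclobutane bonds.
2. Feature: C8 (the exocyclic methylene carbon) and C4 (the O- and Me-bearing carbon) face each other across the nine-membered ring, with C5–C7 on one side and C9, C1, C2, C3 on the other. A C4–C8 bond divides that ring into a six- and a five-membered ring, and C4=O plus C8=CH2 are the two ends left when HO–C4–C8–CH2–OTs fragments.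
3. Forward ring order: cyclobutane ([2+2]); cyclohexanone opened and re-closed as the trans-fused six-membered ring (C8–C4); cyclopentene (C7–C8 alkylation, then C5 to C4 addition); nine-membered ring by fragmentation; pyran by [4+2].
4. Stereochemistry: C1 comes from the catalyst-controlled photocycloaddition. C9 is set by base equilibration to the trans cyclobutane ester while the six-membered ring is open, because it cannot be corrected later. C4 and C8 of the hydrindenol are temporary.
5. The E-alkene comes from stereospecific inversion of the Z-alkene. C4, C5 and C1′ are set in the final suprafacial cycloaddition on the exposed face of that alkene.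

Key step: step 13

Remarks on the chemistry: atom labels C1–C11 follow caryophyllane numbering (C1/C9 ring-fusion CH, C4 bears O and Me, C8 bears =CH2, C15 is the methylene carbon, C1′ bears the isopropyl group). The enantiomer of the chiral Lewis acid in step 1 is assumed to be the one that gives the (6R) adduct. Compound 16 and a THF solution of LiPPh2 are assumed purchasable. Salts and conjugate bases of a numbered compound are treated as that compound; species with a different covalent framework carry their own numbers.

**Route**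

Step 1
Reactants: 1 2-cyclohexen-1-one; 2 isobutene
Product: 4 (1R,6R)-7,7-dimethylbicyclo[4.2.0]octan-2-one (cis-fused), via trans-fused photoadduct 3 (not isolated)
Conditions: chiral oxazaborolidine·AlBr3 (50 mol %), 2 (excess), CH2Cl2, −75 °C, hν (366 nm); then basic Al2O3, CH2Cl2, rt
Reagents that add atoms: none
Why: A Lewis-acid-catalysed enantioselective enone–alkene [2+2] photocycloaddition should give the head-to-tail adduct (CMe2 on the former β-carbon) with the chiral Lewis acid shielding one enone face, so that C6 (the future C1) is set as R; the α-centre is then epimerised to the cis-fused ketone and is reset in step 3.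

Step 2
Reactants: 4
Product: 5 (1R,6R)-3-(hydroxyimino)-7,7-dimethylbicyclo[4.2.0]octan-2-one
Conditions: isoamyl nitrite, KOt-Bu, t-BuOH/THF, 0 °C; aq. HCl
Reagents that add atoms: isoamyl nitrite, CC(C)CCON=O
Why: Base-mediated α-nitrosation should occur at the only α-methylene (C3), followed by tautomerisation to the oxime; the ring-fusion α-CH cannot form an oxime and no stereocentre is created.

Step 3
Reactants: 5
Product: 9 (1S,2R)-2-(2-cyanoethyl)-3,3-dimethylcyclobutane-1-carboxylic acid, via oxime tosylate 6 (not isolated), via cis cyano ester 7 (not isolated), via trans cyano ester 8 (not isolated)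
Conditions: TsCl, Et3N, DMAP (cat.), CH2Cl2, 0 °C; then NaOMe, MeOH, 0 → 60 °C; then NaOH, H2O, 50 °C; aq. HCl
Reagents that add atoms: p-toluenesulfonyl chloride, Cc1ccc(cc1)S(Cl)(=O)=O (atoms in 6 only); sodium methoxide, [Na+].[O-]C (atoms in 7 and 8 only); sodium hydroxide, [Na+].[OH-] (carboxyl oxygen of 9)
Why: Methoxide attack on the ketone of the oxime sulfonate should trigger a Beckmann fragmentation (C2–C3 cleavage to ester and nitrile), the methoxide then equilibrates the ester-bearing carbon to the more stable trans-1,2-disubstituted cyclobutane (this fixes the future C9 relative to C1), and hydroxide saponifies the ester without touching the nitrile.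

Step 4
Reactants: 9
Product: 11 3-[(1R,4S)-4-(2-diazoacetyl)-2,2-dimethylcyclobutyl]propanenitrile, via acid chloride 10 (not isolated)
Conditions: (COCl)2, DMF (cat.), CH2Cl2, 0 °C → rt; then CH2N2 (excess), Et2O, 0 °C
Reagents that add atoms: oxalyl chloride, ClC(=O)C(Cl)=O (Cl in 10 only); diazomethane, C=[N+]=[N-]
Why: Acyl chloride formation and acylation of diazomethane (first half of an Arndt–Eistert homologation) should proceed with the nitrile inert, and the trans arrangement is the thermodynamic one, so it is not at risk.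

Step 5
Reactants: 11
Product: 13 tert-butyl 2-[(1R,2R)-2-(2-cyanoethyl)-3,3-dimethylcyclobutyl]acetate, via ketene 12 (not isolated)
Conditions: PhCO2Ag (10 mol %), Et3N, t-BuOH, 60 °C, dark
Reagents that add atoms: tert-butanol, CC(C)(C)O
Why: The silver-catalysed Wolff rearrangement (1,2-shift of the cyclobutyl carbon with retention) should give the ketene, which t-BuOH traps; this places the future C8 between C9 and the carboxyl carbon (future C15), and C9, no longer α to a carbonyl, is locked trans to C1.

Step 6
Reactants: 13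
Product: 15 tert-butyl (1S,6R)-7,7-dimethyl-3-oxobicyclo[4.2.0]octane-2-carboxylate (C2 epimerisable, partly enolised), via enamino ester 14 (not isolated)
Conditions: LiHMDS (1.3 equiv), THF, −78 → 0 °C; then 1 M aq. HCl/THF, rt
Reagents that add atoms: water, O
Why: In a Thorpe–Ziegler-type cyclisation the lithium enolate of the tert-butyl ester should add 6-exo-dig to the nitrile (the tert-butyl ester being too poor an acyl acceptor for the competing Claisen closure from the nitrile α-carbon), and mild acid hydrolyses the β-enamino ester to the β-keto ester; the trans ring fusion cannot epimerise.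

Step 7
Reactants: 16 ethyl (Z)-3-iodoprop-2-enoate
Product: 17 (Z)-3-iodoprop-2-en-1-ol
Conditions: DIBAL-H (2.2 equiv), CH2Cl2, −78 → 0 °C; aq. Rochelle salt
Reagents that add atoms: none
Why: Hydride reduction of the ester to the allylic alcohol should leave the Z-iodoalkene untouched at low temperature.

Step 8
Reactants: 17
Product: 18 (Z)-3-bromo-1-iodoprop-1-ene
Conditions: CBr4, PPh3, CH2Cl2, 0 °C
Reagents that add atoms: carbon tetrabromide, BrC(Br)(Br)Br
Why: Appel bromination of the primary allylic alcohol runs under neutral conditions and should retain the Z geometry.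

Step 9
Reactants: 15; 18
Product: 19 tert-butyl (1S,2R,6R)-2-[(2Z)-3-iodoprop-2-en-1-yl]-7,7-dimethyl-3-oxobicyclo[4.2.0]octane-2-carboxylate
Conditions: K2CO3, acetone, 50 °C
Reagents that add atoms: none
Why: C-alkylation of the β-keto ester enolate with the allylic bromide creates the quaternary C8, the electrophile being expected to enter axially, anti to H-9; either C8 epimer would serve, since the next ring closure is tether-controlled and C8 later becomes sp2.

Step 10
Reactants: 19
Product: 21 tert-butyl (1R,2S,5R,8R)-8-hydroxy-4,4-dimethyltricyclo[6.3.0.0(2,5)]undec-9-ene-1-carboxylate (cis-fused hydrindenol on a trans-fused cyclobutane; five-membered ring anti to H-9), via alkenyllithium 20 (not isolated)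
Conditions: t-BuLi (2.1 equiv), THF, −78 °C; AcOH, −78 °C
Reagents that add atoms: tert-butyllithium, [Li]C(C)(C)C (Li in 20 only)
Why: Iodine–lithium exchange at the Z-alkenyl iodide should outpace carbonyl addition of t-BuLi at −78 °C, and the alkenyllithium then adds to the neighbouring ketone rather than the hindered tert-butyl ester (Parham-type cyclisation, 5-exo-trig onto C=O); the three-atom Z-tether forces the new C4–C5 bond onto the face that carries C7, so the ring fusion is cis.

Step 11
Reactants: 21
Product: 22 (1S,2S,5R,8R)-1-(hydroxymethyl)-4,4-dimethyltricyclo[6.3.0.0(2,5)]undec-9-en-8-ol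
Conditions: LiAlH4, THF, 0 °C → rt; Fieser work-up
Reagents that add atoms: none
Why: Hydride reduction of the tert-butyl ester to the primary alcohol should proceed on the aluminate of the tertiary alcohol without change at any stereocentre.

Step 12
Reactants: 22
Product: 23 [(1S,2S,5R,8R)-8-hydroxy-4,4-dimethyltricyclo[6.3.0.0(2,5)]undec-9-en-1-yl]methyl 4-methylbenzenesulfonate
Conditions: TsCl (1.2 equiv), pyridine, DMAP (cat.), CH2Cl2, 0 °C → rt
Reagents that add atoms: p-toluenesulfonyl chloride, Cc1ccc(cc1)S(Cl)(=O)=O
Why: Sulfonylation should be selective for the primary alcohol, since the bridgehead tertiary alcohol does not react under these conditions.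

Step 13
Reactants: 23
Product: 24 (1R,5Z,9S)-11,11-dimethyl-8-methylidenebicyclo[7.2.0]undec-5-en-4-one
Conditions: KHMDS (1.0 equiv), THF, −78 → 0 °C; pH 7 buffer
Reagents that add atoms: none
Why: Deprotonation of the bridgehead alcohol gives the C4 alkoxide, whose lone pair forms C4=O while the C4–C8 σ-bond becomes the C8=CH2 π-bond and tosylate leaves from the angular CH2; this is a concerted Grob (Wharton) fragmentation of a cyclic 1,3-diol monosulfonate, a known way to medium-ring alkenyl ketones. No ring is closed: the nine-membered ring is released by cleaving the bond shared by the six- and five-membered rings, helped by relief of the strain of the trans-fused cyclobutane–cyclohexane unit. No stereocentre is created; C4 and C8 become sp2, C1 and C9 are untouched, and the cyclopentene alkene is delivered as the Z-enone. The step needs fragmentation to outrun 4-exo-tet oxetane formation and base-mediated migration of the skipped diene into conjugation. The neopentyl CH2OTs resists SN2 attack, the freely rotating C8–CH2OTs bond can always lie anti-periplanar to C4–C8, and one equivalent of a hindered amide base at low temperature leaves no base once potassium tosylate has formed.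

Step 14
Reactants: 24
Product: 26 (1R,4E,9S)-11,11-dimethyl-8-methylidenebicyclo[7.2.0]undec-4-en-4-yl trifluoromethanesulfonate (ring carbons C3 and C6 cis), via lithium enolate 25 (not isolated)
Conditions: L-Selectride (1.05 equiv), THF, −78 °C; then PhNTf2, −78 → 0 °C
Reagents that add atoms: N-phenylbis(trifluoromethanesulfonimide), O=S(=O)(N(c1ccccc1)S(=O)(=O)C(F)(F)F)C(F)(F)F; L-Selectride, [Li+].CCC(C)[BH-](C(C)CC)C(C)CC (Li in 25 only)
Why: Conjugate hydride addition to the β-monosubstituted Z-enone should give the C4–C5 enolate regiospecifically (the reason for carrying the ring alkene through the fragmentation), with C3 and C6 cis as in the s-trans enone, and O-triflation traps it without equilibration.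

Step 15
Reactants: 26
Product: 27 (1R,4Z,9S)-4,11,11-trimethyl-8-methylidenebicyclo[7.2.0]undec-4-ene ((−)-isocaryophyllene)
Conditions: MeMgBr, Fe(acac)3 (5 mol %), THF/NMP, −30 → 0 °C
Reagents that add atoms: methylmagnesium bromide, C[Mg]Br
Why: Iron-catalysed Kumada-type coupling of the alkenyl triflate with the methyl Grignard reagent should install the C4 methyl with retention of alkene geometry and leave the exocyclic methylene alone.

Step 16
Reactants: 27
Product: 28 (1R,4R,6S,10S)-4,12,12-trimethyl-9-methylidene-5-oxatricyclo[8.2.0.0(4,6)]dodecane (cis-4,5-epoxide)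
Conditions: m-CPBA (1.0 equiv), CH2Cl2, −20 → 0 °C
Reagents that add atoms: m-chloroperoxybenzoic acid, OOC(=O)c1cccc(Cl)c1
Why: The electron-rich trisubstituted alkene should be epoxidised in preference to the 1,1-disubstituted methylene with syn addition (C3 and C6 stay cis); the face of attack (outer face drawn) is immaterial because both oxirane centres are erased in step 17.

Step 17
Reactants: 28
Product: 31 (1R,4E,9S)-4,11,11-trimethyl-8-methylidenebicyclo[7.2.0]undec-4-ene ((−)-β-caryophyllene), via phosphino alkoxide 29 (not isolated), via phosphonium betaine 30 (not isolated)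
Conditions: LiPPh2, THF, rt; then MeI, rt
Reagents that add atoms: lithium diphenylphosphide, [Li]P(c1ccccc1)c1ccccc1 (atoms in 29 and 30 only); iodomethane, CI (atoms in 30 only)
Why: In this phosphorus-betaine olefin inversion the phosphide should open the oxirane at the secondary C5 with inversion, P-methylation gives the betaine, and syn-cycloelimination of the phosphine oxide then turns the cis-epoxide stereospecifically into the E-alkene.

Step 18
Reactants: 31; 32 syncarpic acid; 33 isobutyraldehyde
Product: 35 Myrtucommulone K, via isobutylidenesyncarpic acid 34 (not isolated)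
Conditions: pyrrolidine (10 mol %), AcOH (10 mol %), 4 Å MS, toluene, rt → 80 °C
Reagents that add atoms: none
Why: Amine-catalysed Knoevenagel condensation generates the electron-poor 1-oxadiene 34, which the strained E-alkene of 31 should trap in an inverse-electron-demand hetero-Diels–Alder reaction in preference to the exocyclic methylene (C4 bonding to O, C5 to C1′); suprafacial addition makes the pyran trans-fused, attack on the exposed face of C4=C5 (the face peracids use) gives 4R,5S, and the orientation with the trione ring over the C4-methyl/C6 edge places H-1′ cis to H-5 (1′R).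

**Compound list**

1 | 2-cyclohexen-1-one | O=C1C=CCCC1 | starting material
2 | isobutene (2-methylpropene) | C=C(C)C | starting material
3 | (1S,6R)-7,7-dimethylbicyclo[4.2.0]octan-2-one (trans-fused) | O=C1CCC[C@@H]2[C@@H]1CC2(C)C | intermediate (not isolated)
4 | (1R,6R)-7,7-dimethylbicyclo[4.2.0]octan-2-one (cis-fused) | O=C1CCC[C@@H]2[C@H]1CC2(C)C | intermediate
5 | (1R,6R)-3-(hydroxyimino)-7,7-dimethylbicyclo[4.2.0]octan-2-one (oxime geometry not defined) | O=C1C(=NO)CC[C@@H]2[C@H]1CC2(C)C | intermediate
6 | (1R,6R)-7,7-dimethyl-3-[(tosyloxy)imino]bicyclo[4.2.0]octan-2-one | O=C1C(=NOS(=O)(=O)c3ccc(C)cc3)CC[C@@H]2[C@H]1CC2(C)C | intermediate (not isolated)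
7 | methyl (1R,2R)-2-(2-cyanoethyl)-3,3-dimethylcyclobutane-1-carboxylate (cis) | N#CCC[C@@H]1[C@H](C(=O)OC)CC1(C)C | intermediate (not isolated)
8 | methyl (1S,2R)-2-(2-cyanoethyl)-3,3-dimethylcyclobutane-1-carboxylate (trans) | N#CCC[C@@H]1[C@@H](C(=O)OC)CC1(C)C | intermediate (not isolated)
9 | (1S,2R)-2-(2-cyanoethyl)-3,3-dimethylcyclobutane-1-carboxylic acid | N#CCC[C@@H]1[C@@H](C(=O)O)CC1(C)C | intermediate
10 | (1S,2R)-2-(2-cyanoethyl)-3,3-dimethylcyclobutane-1-carbonyl chloride | N#CCC[C@@H]1[C@@H](C(=O)Cl)CC1(C)C | intermediate (not isolated)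
11 | 3-[(1R,4S)-4-(2-diazoacetyl)-2,2-dimethylcyclobutyl]propanenitrile | N#CCC[C@@H]1[C@@H](C(=O)C=[N+]=[N-])CC1(C)C | intermediate
12 | 3-[(1R,4S)-2,2-dimethyl-4-(2-oxoethenyl)cyclobutyl]propanenitrile (ketene) | N#CCC[C@@H]1[C@@H](C=C=O)CC1(C)C | intermediate (not isolated)
13 | tert-butyl 2-[(1R,2R)-2-(2-cyanoethyl)-3,3-dimethylcyclobutyl]acetate | N#CCC[C@@H]1[C@@H](CC(=O)OC(C)(C)C)CC1(C)C | intermediate
14 | tert-butyl (1S,6R)-3-amino-7,7-dimethylbicyclo[4.2.0]oct-2-ene-2-carboxylate | NC=2CC[C@@H]1[C@@H](C=2C(=O)OC(C)(C)C)CC1(C)C | intermediate (not isolated)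
15 | tert-butyl (1S,6R)-7,7-dimethyl-3-oxobicyclo[4.2.0]octane-2-carboxylate (C2 not defined) | O=C2CC[C@@H]1[C@@H](C2C(=O)OC(C)(C)C)CC1(C)C | intermediate
16 | ethyl (Z)-3-iodoprop-2-enoate | CCOC(=O)/C=C\I | starting material
17 | (Z)-3-iodoprop-2-en-1-ol | OC/C=C\I | intermediate
18 | (Z)-3-bromo-1-iodoprop-1-ene | BrC/C=C\I | intermediate
19 | tert-butyl (1S,2R,6R)-2-[(2Z)-3-iodoprop-2-en-1-yl]-7,7-dimethyl-3-oxobicyclo[4.2.0]octane-2-carboxylate | O=C2CC[C@@H]1[C@@H]([C@@]2(C/C=C\I)C(=O)OC(C)(C)C)CC1(C)C | intermediate
20 | alkenyllithium from 19 (Li in place of I) | O=C2CC[C@@H]1[C@@H]([C@@]2(C/C=C\[Li])C(=O)OC(C)(C)C)CC1(C)C | intermediate (not isolated)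
21 | tert-butyl (1R,2S,5R,8R)-8-hydroxy-4,4-dimethyltricyclo[6.3.0.0(2,5)]undec-9-ene-1-carboxylate | O[C@@]23CC[C@@H]1[C@@H]([C@]2(C(=O)OC(C)(C)C)CC=C3)CC1(C)C | intermediate
22 | (1S,2S,5R,8R)-1-(hydroxymethyl)-4,4-dimethyltricyclo[6.3.0.0(2,5)]undec-9-en-8-ol | O[C@@]23CC[C@@H]1[C@@H]([C@]2(CO)CC=C3)CC1(C)C | intermediate
23 | [(1S,2S,5R,8R)-8-hydroxy-4,4-dimethyltricyclo[6.3.0.0(2,5)]undec-9-en-1-yl]methyl 4-methylbenzenesulfonate | O[C@@]23CC[C@@H]1[C@@H]([C@]2(COS(=O)(=O)c4ccc(C)cc4)CC=C3)CC1(C)C | intermediate (key-step precursor)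
24 | (1R,5Z,9S)-11,11-dimethyl-8-methylidenebicyclo[7.2.0]undec-5-en-4-one | C=C1C/C=C\C(=O)CC[C@@H]2[C@@H]1CC2(C)C | intermediate (key-step product)
25 | lithium (1R,4E,9S)-11,11-dimethyl-8-methylidenebicyclo[7.2.0]undec-4-en-4-olate | [Li+].C=C1CC/C=C([O-])\CC[C@@H]2[C@@H]1CC2(C)C | intermediate (not isolated)
26 | (1R,4E,9S)-11,11-dimethyl-8-methylidenebicyclo[7.2.0]undec-4-en-4-yl trifluoromethanesulfonate | C=C1CC/C=C(OS(=O)(=O)C(F)(F)F)\CC[C@@H]2[C@@H]1CC2(C)C | intermediate
27 | (1R,4Z,9S)-4,11,11-trimethyl-8-methylidenebicyclo[7.2.0]undec-4-ene ((−)-isocaryophyllene) | C=C1CC/C=C(C)\CC[C@@H]2[C@@H]1CC2(C)C | intermediate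
28 | (1R,4R,6S,10S)-4,12,12-trimethyl-9-methylidene-5-oxatricyclo[8.2.0.0(4,6)]dodecane | C=C1CC[C@@H]3O[C@]3(C)CC[C@@H]2[C@@H]1CC2(C)C | intermediate
29 | lithium (1R,4R,5R,9S)-5-(diphenylphosphanyl)-4,11,11-trimethyl-8-methylidenebicyclo[7.2.0]undecan-4-olate | [Li+].C=C1CC[C@@H](P(c3ccccc3)c4ccccc4)[C@](C)([O-])CC[C@@H]2[C@@H]1CC2(C)C | intermediate (not isolated)
30 | (1R,4R,5R,9S)-4,11,11-trimethyl-8-methylidene-5-[methyl(diphenyl)phosphaniumyl]bicyclo[7.2.0]undecan-4-olate | C=C1CC[C@@H]([P+](C)(c3ccccc3)c4ccccc4)[C@](C)([O-])CC[C@@H]2[C@@H]1CC2(C)C | intermediate (not isolated)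
31 | (1R,4E,9S)-4,11,11-trimethyl-8-methylidenebicyclo[7.2.0]undec-4-ene ((−)-β-caryophyllene) | C=C1CC/C=C(C)/CC[C@@H]2[C@@H]1CC2(C)C | intermediate
32 | syncarpic acid | CC1(C)C(=O)CC(=O)C(C)(C)C1=O | starting material
33 | isobutyraldehyde | CC(C)C=O | starting material
34 | 2-(2-methylpropylidene)-4,4,6,6-tetramethylcyclohexane-1,3,5-trione (isobutylidenesyncarpic acid) | CC(C)C=C1C(=O)C(C)(C)C(=O)C(C)(C)C1=O | intermediate (not isolated)
35 | Myrtucommulone K (1R,9S,4R,5S,1′R) | C=C1CC[C@H]2[C@@H](C(C)C)C3=C(O[C@]2(C)CC[C@@H]2[C@@H]1CC2(C)C)C(C)(C)C(=O)C(C)(C)C3=O | target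

**Step count and risks**

Total: 18 steps. Longest linear sequence: 16 steps (steps 1–6 and 9–18); steps 7–8 are a two-step side branch that joins at step 9.

Steps most likely to fail:

Step 18. Poor control of the oxadiene orientation (C1′) or of the alkene face would give diastereomeric adducts, and the exocyclic methylene could compete.

Step 6. Deprotonation next to the nitrile, Claisen closure onto the ester or intermolecular nitrile condensation may compete with the wanted enolate-to-nitrile closure. The fallback sets out from 13 and turns the nitrile into an ester acceptor. Platinum-catalysed neutral hydration (phosphinito Pt(II) hydride catalyst, aq. EtOH, 80 °C) gives tert-butyl 2-[(1R,2R)-2-(3-amino-3-oxopropyl)-3,3-dimethylcyclobutyl]acetate F1. DMF dimethyl acetal in methanol at 60 °C converts it into tert-butyl 2-[(1R,2R)-2-(3-methoxy-3-oxopropyl)-3,3-dimethylcyclobutyl]acetate F2. A Dieckmann condensation (KOt-Bu, THF, 0 °C), in which the tert-butyl ester is the poorer electrophile so that only its enolate acylates, returns to 15.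

Step 17. Backside opening of the trisubstituted oxirane at C5 by the phosphide may be slow in the medium ring, or the betaine may collapse poorly. The fallback sets out from 27. Catalytic OsO4/NMO dihydroxylation of the trisubstituted alkene gives (1R,4R,5S,9S)-4,11,11-trimethyl-8-methylidenebicyclo[7.2.0]undecane-4,5-diol F3. Mesylation of the secondary hydroxyl (MsCl, Et3N) gives (1R,4R,5S,9S)-4-hydroxy-4,11,11-trimethyl-8-methylidenebicyclo[7.2.0]undecan-5-yl methanesulfonate F4. K2CO3 in methanol closes the oxirane with inversion at C5 to the trans-epoxide (1R,4R,6R,10S)-4,12,12-trimethyl-9-methylidene-5-oxatricyclo[8.2.0.0(4,6)]dodecane F5. Oxygen-atom transfer with retention of geometry (cat. MeReO3, PPh3) then rejoins the route at 31.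

Further compounds

F1 | step 6 | tert-butyl 2-[(1R,2R)-2-(3-amino-3-oxopropyl)-3,3-dimethylcyclobutyl]acetate | NC(=O)CC[C@@H]1[C@@H](CC(=O)OC(C)(C)C)CC1(C)C
F2 | step 6 | tert-butyl 2-[(1R,2R)-2-(3-methoxy-3-oxopropyl)-3,3-dimethylcyclobutyl]acetate | COC(=O)CC[C@@H]1[C@@H](CC(=O)OC(C)(C)C)CC1(C)C
F3 | step 17 | (1R,4R,5S,9S)-4,11,11-trimethyl-8-methylidenebicyclo[7.2.0]undecane-4,5-diol | C=C1CC[C@H](O)[C@](C)(O)CC[C@@H]2[C@@H]1CC2(C)C
F4 | step 17 | (1R,4R,5S,9S)-4-hydroxy-4,11,11-trimethyl-8-methylidenebicyclo[7.2.0]undecan-5-yl methanesulfonate | C=C1CC[C@H](OS(C)(=O)=O)[C@](C)(O)CC[C@@H]2[C@@H]1CC2(C)C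
F5 | step 17 | (1R,4R,6R,10S)-4,12,12-trimethyl-9-methylidene-5-oxatricyclo[8.2.0.0(4,6)]dodecane | C=C1CC[C@H]3O[C@]3(C)CC[C@@H]2[C@@H]1CC2(C)C
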